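At late times the flask with 0.77 M of first end groups should stand on a plateau. The blue run falls from 41.7% to 4.4% within 0.250 min, then lies flat from 1.33 min on, as the green run does from 0.833 min on. Those six readings of first end groups average 0.900% of the charge. This mean is the plateau share, the part of the charge still read as first end groups once the readings stop falling. It shows no trend between 0.39 M and 1.5 M.

So at 5.0 min, ten times the time of the blue reading at 0.500 min, this flask should stand at 99.1% reacted. Waiting promises no gain. The gas stays held at 200 mM, where both runs read the plateau. This reckoning gives no figure for bound second end groups.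

| setting | green | blue | flask |
|---|---|---|---|
| first end groups | 0.39 M | 1.5 M | 0.77 M |
| gas | 200 mM (held) | 200 mM (held) | 200 mM (held) |
| remark | run made earlier | run made earlier |  |
| time |  |  | 5.0 min |

| run | time / min | first end groups / % | links / % |
|---|---|---|---|
| green | 0.833 | 0.9 | 99.5 |
| green | 1.50 | 0.4 | 99.0 |
| green | 2.50 | 1.0 | 99.3 |
| green | 3.00 | 0.9 | 99.1 |
| blue | 0.250 | 41.7 | 59.8 |
| blue | 0.500 | 4.4 | 96.0 |
| blue | 1.33 | 0.6 | 98.9 |
| blue | 3.00 | 1.6 | 98.5 |

(readings scatter by 0.5 percentage points)

- at the start none of the gas is in solution
- the earlier runs do not show how much of second end groups is bound; that part of a forecast is a guess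

* part of the first end groups that has reacted at 5.0 min
* share of the unused second end groups that is free and not bound as idle adduct, at 5.0 min

The forecast gives 99.1% reacted and 50% free, the latter “a guess, around half, with a wide range”. The flask gives 99.3% reacted and 94.6% free.

    first end groups + second end groups ⇌ links + by-product (K = 16.0, k = 2.50 L mol⁻¹ s⁻¹)
    second end groups + by-product ⇌ idle adduct, settled at all times (K = 2.60 L mol⁻¹)
    gas ⇌ second end groups, rate k3*(csat - [second end groups]) (kL = 0.360 s⁻¹)
    crystals ⇌ by-product, rate k4*(cs4 - [by-product]) while solid is left; crystals form when [by-product] > cs4 (solubility = 22.0 mM, k = 1.30 s⁻¹)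

The neighbouring flask, charged with 1.3 M of first end groups, takes the same plateau share and so the same reckoning, 99.1% reacted, and it gives 99.3% with 94.6% free. Against the asked flask its crystals rise from 0.731 M to 1.26 M, while by-product in solution stands at 0.0220 M in both. First end groups are its limiting reagent, with 0.68% of their charge left at 5.00 min.

All runs are simulated for substances that don't exist; the scatter is artificial.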